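**Retrosynthetic overview**
1. Naamidine E ⇒ last C–N bond (silyl-mediated amidine condensation): the 2-aminoimidazole "naamine" core + intact 1-methylparabanic acid, as in the presumed biogenesis.
2. Naamine core ⇒ C5–CH2 bond: 2-amino-1-methyl-4-(4-methoxybenzyl)imidazole + the o-quinone methide of 2,5-dihydroxy-3,4-dimethoxybenzyl alcohol, so the hydroquinone stays unprotected and no tetra-oxygenated amino acid is needed.
3. Imidazole ring ⇒ α-(methylamino)ketone + cyanamide (guanylation/cyclodehydration, the biogenetic amino ketone + C1N2 logic), run in the same flask as line 2.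
4. Amino ketone ⇒ Boc-sarcosine Weinreb amide + 4-MeOC6H4CH2MgCl; hydroquinone alcohol ⇒ 3-hydroxy-4,5-dimethoxybenzaldehyde by reduction and Teuber para-oxidation.
5. Ring order: both benzene rings are bought; the 2-aminoimidazole ring is the only ring made (step 5); the imidazolidinedione ring is bought and attached last (step 6).

Assumption: the target has no stereocentre or stereogenic double bond, so the achiral compound itself is the required single species and no asymmetric step is needed; 1-methylparabanic acid, the 4-methoxybenzyl Grignard solution and 3-hydroxy-4,5-dimethoxybenzaldehyde are taken as catalogue chemicals.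

**Route**

Step 1
Reactants: 1 N-(tert-butoxycarbonyl)-N-methylglycine (Boc-sarcosine)
Product: 3 tert-butyl N-{2-[methoxy(methyl)amino]-2-oxoethyl}-N-methylcarbamate (Boc-sarcosine Weinreb amide), via acyl imidazolide 2 (not isolated)
Conditions: CDI (1.1 equiv), CH2Cl2, rt, 1 h; then MeNH(OMe)·HCl (1.2 equiv), rt, 16 h
Reagents that add atoms: N,O-dimethylhydroxylamine hydrochloride, CNOC.Cl
Why: Amide coupling through the acyl imidazolide (Weinreb amide formation); the imidazole released frees the amine from its hydrochloride, and no stereocentre is involved.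

Step 2
Reactants: 3 Boc-sarcosine Weinreb amide; 4 (4-methoxybenzyl)magnesium chloride
Product: 5 tert-butyl N-[3-(4-methoxyphenyl)-2-oxopropyl]-N-methylcarbamate
Conditions: 4 (1.6 equiv, 0.25 M in THF), THF, −15 to 0 °C, 2 h; cold 1 M HCl (aq) quench
Reagents that add atoms: none
Why: Weinreb ketone synthesis: the benzylic Grignard adds once because the magnesium-chelated tetrahedral adduct survives until the quench, the Boc carbamate is inert at this temperature, and no stereocentre is formed.

Step 3
Reactants: 6 3-hydroxy-4,5-dimethoxybenzaldehyde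
Product: 7 5-(hydroxymethyl)-2,3-dimethoxyphenol
Conditions: NaBH4 (0.6 equiv), MeOH, 0 °C, 30 min; H2O work-up
Reagents that add atoms: none
Why: Chemoselective NaBH4 reduction of the aryl aldehyde; the phenol is only deprotonated, and no stereocentre is formed.

Step 4
Reactants: 7 5-(hydroxymethyl)-2,3-dimethoxyphenol
Product: 9 2-(hydroxymethyl)-5,6-dimethoxybenzene-1,4-diol, via quinone 8 (not isolated)
Conditions: K2[ON(SO3)2] (2.2 equiv), aq KH2PO4/acetone, 0 °C to rt, 1 h; then Na2S2O4 (aq), EtOAc, rt, Ar
Reagents that add atoms: potassium nitrosodisulfonate K2[ON(SO3)2], [K+].[K+].[O]N(S(=O)(=O)[O-])S(=O)(=O)[O-]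
Why: Teuber oxidation: the nitrosodisulfonate radical removes the phenolic hydrogen and a second equivalent oxidises the free para position (ortho to the CH2OH arm) to the 2,3-dimethoxy-1,4-benzoquinone 8, the same conversion that turns 2,3-dimethoxy-5-alkylphenols into ubiquinone-type quinones, and Na2S2O4 reduces 8 to the hydroquinone in the same flask; no stereocentre is formed.

Step 5
Reactants: 5 tert-butyl N-[3-(4-methoxyphenyl)-2-oxopropyl]-N-methylcarbamate; 9 2-(hydroxymethyl)-5,6-dimethoxybenzene-1,4-diol; 10 cyanamide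
Product: 13 2-{[2-amino-4-(4-methoxybenzyl)-1-methyl-1H-imidazol-5-yl]methyl}-5,6-dimethoxybenzene-1,4-diol, via amino ketone hydrochloride 11 (not isolated), via 2-aminoimidazole 12 (not isolated)
Conditions: 4 M HCl in dioxane, rt, 1 h, concentrate; then 10 (2 equiv), degassed H2O, pH 4.5 (NaOH), 95 °C, 2 h; then 9 (1.2 equiv in EtOH, slow addition), 85 °C, 3 h, Ar; NaHCO3 work-up
Reagents that add atoms: none
Why: Proposed new method: Boc removal gives the α-(methylamino)ketone salt, whose Marckwald-type condensation with cyanamide (N-guanylation, cyclisation onto the ketone, dehydration) is the known way to 1-methyl-4-benzyl-2-aminoimidazoles; the new part is to keep the enamine-like C5–H of 12 in the same hot, weakly acidic water and let it capture the o-quinone methide that 9 forms by loss of water, a Friedel–Crafts-type C-benzylation whose closest known relatives are the C4/C5 alkylation of 2-aminoimidazoles by aldehydes and stabilised carbocations and the C3 alkylation of indoles by o-hydroxybenzyl alcohols; N-adducts are o-hydroxybenzylamines that revert to the quinone methide on heating, so the C–C product is the thermodynamic sink, cyanamide is too weak a nucleophile to compete, rearomatisation leaves the hydroquinone free, and no stereocentre is formed.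

Step 6
Reactants: 13 2-{[2-amino-4-(4-methoxybenzyl)-1-methyl-1H-imidazol-5-yl]methyl}-5,6-dimethoxybenzene-1,4-diol; 14 1-methylimidazolidine-2,4,5-trione (1-methylparabanic acid)
Product: 18 naamidine E, via O-silyl imidate 15 (not isolated), via bis-silyl ether 16 (not isolated), via bis-silyl naamidine 17 (not isolated)
Conditions: 14 (1.5 equiv), BSA (5 equiv), MeCN, reflux, 1 h; then 13, MeCN/toluene, reflux, 16 h, Ar; then 1 M HCl (aq)/THF, rt
Reagents that add atoms: none
Why: Silyl-mediated amidine-forming condensation: BSA turns 14 into the O-silyl imidate at the N3–C4 lactam and masks both phenols of 13 as trimethylsilyl ethers, the 2-amino group adds at C4 and trimethylsilanol leaves to give the N-acylamidine (the known way of joining naamine-type amines to 1-methylparabanic acid), and the acidic work-up cleaves the aryl silyl ethers; no stereocentre is formed.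

**Compound list**
1 | N-(tert-butoxycarbonyl)-N-methylglycine (Boc-sarcosine) | CN(CC(=O)O)C(=O)OC(C)(C)C | starting material
2 | tert-butyl N-[2-(1H-imidazol-1-yl)-2-oxoethyl]-N-methylcarbamate (acyl imidazolide) | CN(CC(=O)n1ccnc1)C(=O)OC(C)(C)C | intermediate
3 | tert-butyl N-{2-[methoxy(methyl)amino]-2-oxoethyl}-N-methylcarbamate | CON(C)C(=O)CN(C)C(=O)OC(C)(C)C | intermediate
4 | (4-methoxybenzyl)magnesium chloride | COc1ccc(C[Mg]Cl)cc1 | starting material
5 | tert-butyl N-[3-(4-methoxyphenyl)-2-oxopropyl]-N-methylcarbamate | COc1ccc(CC(=O)CN(C)C(=O)OC(C)(C)C)cc1 | intermediate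
6 | 3-hydroxy-4,5-dimethoxybenzaldehyde | COc1cc(C=O)cc(O)c1OC | starting material
7 | 5-(hydroxymethyl)-2,3-dimethoxyphenol | COc1cc(CO)cc(O)c1OC | intermediate
8 | 2-(hydroxymethyl)-5,6-dimethoxy-1,4-benzoquinone | COC1=C(OC)C(=O)C(CO)=CC1=O | intermediate
9 | 2-(hydroxymethyl)-5,6-dimethoxybenzene-1,4-diol | COc1c(O)cc(CO)c(O)c1OC | intermediate
10 | cyanamide | NC#N | starting material
11 | 1-(4-methoxyphenyl)-3-(methylamino)propan-2-one hydrochloride | CNCC(=O)Cc1ccc(OC)cc1.Cl | intermediate
12 | 4-(4-methoxybenzyl)-1-methyl-1H-imidazol-2-amine | COc1ccc(Cc2cn(C)c(N)n2)cc1 | intermediate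
13 | 2-{[2-amino-4-(4-methoxybenzyl)-1-methyl-1H-imidazol-5-yl]methyl}-5,6-dimethoxybenzene-1,4-diol | COc1ccc(Cc2nc(N)n(C)c2Cc2cc(O)c(OC)c(OC)c2O)cc1 | intermediate
14 | 1-methylimidazolidine-2,4,5-trione (1-methylparabanic acid) | CN1C(=O)NC(=O)C1=O | starting material
15 | 1-methyl-4-[(trimethylsilyl)oxy]-1H-imidazole-2,5-dione | CN1C(=O)N=C(O[Si](C)(C)C)C1=O | intermediate
16 | 5-{3,4-dimethoxy-2,5-bis[(trimethylsilyl)oxy]benzyl}-4-(4-methoxybenzyl)-1-methyl-1H-imidazol-2-amine | COc1ccc(Cc2nc(N)n(C)c2Cc2cc(O[Si](C)(C)C)c(OC)c(OC)c2O[Si](C)(C)C)cc1 | intermediate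
17 | bis(trimethylsilyl) ether of naamidine E | COc1ccc(Cc2nc(NC3=NC(=O)N(C)C3=O)n(C)c2Cc2cc(O[Si](C)(C)C)c(OC)c(OC)c2O[Si](C)(C)C)cc1 | intermediate
18 | naamidine E, 4-{[5-(2,5-dihydroxy-3,4-dimethoxybenzyl)-4-(4-methoxybenzyl)-1-methyl-1H-imidazol-2-yl]amino}-1-methyl-1H-imidazole-2,5-dione | COc1ccc(Cc2nc(NC3=NC(=O)N(C)C3=O)n(C)c2Cc2cc(O)c(OC)c(OC)c2O)cc1 | target

**Step count and risks**
Total steps: 6. Longest linear sequence: 4 (steps 1, 2, 5, 6; the branch 3, 4, 5, 6 is equally long).

Most likely to fail, in order:

Step 5 (one-flask ring formation and quinone-methide capture). The risks are N-benzylation, self-condensation of 9 and over-alkylation of 13. The fallback sets out from 12 and 6 and comes back to the route at 13. Step 5 is stopped after the cyanamide stage and 12 is isolated (pH 10, EtOAc). The C5–CH2 bond is then made by a different mechanism at the phenol oxidation level: 12 and aldehyde 6 in TFA/CH2Cl2 with Et3SiH (0 °C to rt). This is a Friedel–Crafts hydroxyalkylation at C5 followed by ionic hydrogenation of the doubly stabilised benzylic cation, with the exocyclic nitrogen blocked by protonation. It gives 5-{[2-amino-4-(4-methoxybenzyl)-1-methyl-1H-imidazol-5-yl]methyl}-2,3-dimethoxyphenol F1. Teuber oxidation of F1 as its salt (K2[ON(SO3)2], aq KH2PO4, pH 6) gives 2-{[2-amino-4-(4-methoxybenzyl)-1-methyl-1H-imidazol-5-yl]methyl}-5,6-dimethoxy-1,4-benzoquinone F2, which Na2S2O4 reduces in the same flask to 13; step 6 follows unchanged.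

Step 6 (condensation in the presence of the free, oxidisable hydroquinone). The fallback sets out from 12 (isolated as above) and 14 and comes back at 18. The order of the last two bond formations is reversed so that the hot silylation never meets the hydroquinone. 12 is condensed with 15 (made from 14 and BSA in refluxing MeCN) to give 4-{[4-(4-methoxybenzyl)-1-methyl-1H-imidazol-2-yl]amino}-1-methyl-1H-imidazole-2,5-dione F3. F3 is then C5-benzylated with 9 through the o-quinone methide in (CF3)2CHOH at 50 °C under Ar, giving 18 directly.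

Step 4 (Teuber oxidation and handling of the acid- and air-sensitive alcohol 9). The fallback sets out from 6 and comes back at 9. The radical quinone route is replaced by an ionic Elbs para-hydroxylation at the aldehyde stage, so no quinone is formed and the benzylic alcohol is made last. 6 with K2S2O8 in aq NaOH at 10–20 °C gives potassium 2-formyl-4-hydroxy-5,6-dimethoxyphenyl sulfate F4. Hot dilute HCl hydrolyses the sulfate ester to 2,5-dihydroxy-3,4-dimethoxybenzaldehyde F5, and NaBH4 in MeOH at 0 °C then gives 9.

Further compounds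
F1 | step 5 | 5-{[2-amino-4-(4-methoxybenzyl)-1-methyl-1H-imidazol-5-yl]methyl}-2,3-dimethoxyphenol | COc1ccc(Cc2nc(N)n(C)c2Cc2cc(O)c(OC)c(OC)c2)cc1
F2 | step 5 | 2-{[2-amino-4-(4-methoxybenzyl)-1-methyl-1H-imidazol-5-yl]methyl}-5,6-dimethoxy-1,4-benzoquinone | COc1ccc(Cc2nc(N)n(C)c2CC2=CC(=O)C(OC)=C(OC)C2=O)cc1
F3 | step 6 | 4-{[4-(4-methoxybenzyl)-1-methyl-1H-imidazol-2-yl]amino}-1-methyl-1H-imidazole-2,5-dione | COc1ccc(Cc2cn(C)c(NC3=NC(=O)N(C)C3=O)n2)cc1
F4 | step 4 | potassium 2-formyl-4-hydroxy-5,6-dimethoxyphenyl sulfate | COc1c(O)cc(C=O)c(OS(=O)(=O)[O-])c1OC.[K+]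
F5 | step 4 | 2,5-dihydroxy-3,4-dimethoxybenzaldehyde | COc1c(O)cc(C=O)c(O)c1OC
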